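The lactone ring (ring B) is cut across O2–C3 and C4a–C4, leaving an aryl carboxylate and the two-carbon C3–C4 unit. The plan exploits the para relationship of the C5 and C8 hydroxyl groups of ring A: at the quinone oxidation level C4a is an electrophile next to the carboxyl-bearing C8a, while the carboxylate oxygen stays a nucleophile. A quinone carboxylic acid and a dienal that already carries the whole side chain are joined in one amine-catalysed domino reaction (1,6-oxa-Michael addition, then Michael addition of the dienamine to the quinone). This sets both bonds, both stereocentres and the side-chain alkene, and aromatisation frees the two phenols. Aldehyde oxidation and one ether cleavage finish the synthesis.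

Key step: step 4

Remark: atom numbers are those of the isochromanone core (C1 lactone carbonyl, O2 ring oxygen, C3, C4, C4a, C5 to C8, C8a); ring A is the benzene ring, ring B the lactone ring. The target is taken as drawn: 3S,4R (3,4-trans) with the side-chain CO2Me and CO2H trans (E). The three starting materials are taken as commercial.

Step 1
Reactants: 1 2,4,5-trimethoxybenzoic acid
Product: 2 4-methoxy-3,6-dioxocyclohexa-1,4-diene-1-carboxylic acid
Conditions: (NH4)2Ce(NO3)6 (2.5 equiv), MeCN/H2O 2:1, 0 °C, 15 min; extraction, used at once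
Reagents that add atoms: water, O
Why: Oxidative demethylation of the para-dimethoxy pair to the para-quinone, a known reaction of 1,2,4-trimethoxyarenes, in which the third methoxy group survives as a vinylogous ester and the carboxyl group is untouched.

Step 2
Reactants: 3 dimethyl (E)-pent-2-enedioate; 4 2,2-dimethoxyacetaldehyde
Product: 5 dimethyl (2E)-4-[(E)-2,2-dimethoxyethylidene]pent-2-enedioate
Conditions: piperidine (10 mol %), AcOH (10 mol %), toluene, Dean–Stark trap, reflux
Reagents that add atoms: none
Why: Knoevenagel condensation at the vinylogous malonate CH2 of the glutaconate with a non-enolisable aldehyde; the geometry of the new double bond does not matter, because that bond becomes a single bond in the dienamine of step 4 and is formed anew there.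

Step 3
Reactants: 5 dimethyl (2E)-4-[(E)-2,2-dimethoxyethylidene]pent-2-enedioate
Product: 6 dimethyl (2E)-4-[(E)-2-oxoethylidene]pent-2-enedioate
Conditions: TFA/H2O 9:1, CH2Cl2, 0 °C to rt
Reagents that add atoms: water, O
Why: Acid-catalysed acetal hydrolysis should unmask the aldehyde without touching the two methyl esters.

Step 4
Reactants: 2 4-methoxy-3,6-dioxocyclohexa-1,4-diene-1-carboxylic acid; 6 dimethyl (2E)-4-[(E)-2-oxoethylidene]pent-2-enedioate
Product: 10 methyl (3S,4R)-5,8-dihydroxy-6-methoxy-4-[(E)-1-methoxy-1,4-dioxobut-2-en-2-yl]-1-oxo-3,4-dihydro-1H-isochromene-3-carboxylate, via vinylogous iminium ion 7 (not isolated), via 1,6-adduct dienamine 8 (not isolated), via ene-dione adduct 9 (not isolated)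
Conditions: (R)-2-[diphenyl(trimethylsilyloxy)methyl]pyrrolidine (20 mol %), 6 (1.3 equiv), CHCl3, −20 °C to rt; aq. Na2S2O4 wash
Reagents that add atoms: none
Why: Proposed new method: the amine condenses with the aldehyde of 6 to the vinylogous iminium ion 7, the carboxylate of 2 adds to its δ-carbon (1,6-oxa-Michael addition, O2–C3), and the γ-carbon of the resulting dienamine 8 adds to the quinone carbon next to the carboxyl-bearing carbon (C4a–C4); hydrolysis of the iminium ion and enolisation of ene-dione 9 to the hydroquinone make the sequence irreversible. The closest known reaction types are the amine-catalysed oxa-Michael/Michael domino reaction of 2-(2-nitrovinyl)phenols with enals, 1,6-additions to 2,4-dienals through vinylogous iminium ions, and the enamine α-arylation of aldehydes by quinones. Ring B closes by a 6-endo-trig Michael addition in which the quinone double bond C4a=C8a becomes the ring-fusion bond; the alternative through the dienamine α-carbon would need an eight-membered ring. C3 is set in the oxa-Michael step by the catalyst, whose diphenyl(silyloxy)methyl group shields one face of the planar s-trans iminium ion (on this model the (R)-catalyst leads to 3S), and C4 follows as the 3,4-trans isomer (4R) because ring closure and the reversible γ-deprotonation of the product iminium ion both lead to the more stable trans lactone. The step needs δ- over β-attack on the iminium ion, secured by the fully substituted, ester-bearing β-carbon, and attack at C4a and not at C7 of the quinone, secured by the carboxyl group that both activates C4a and tethers the dienamine. O5 and O8 are carbonyl oxygens until the last proton shifts, so only the carboxylate can act as the oxygen nucleophile.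

Step 5
Reactants: 10 methyl (3S,4R)-5,8-dihydroxy-6-methoxy-4-[(E)-1-methoxy-1,4-dioxobut-2-en-2-yl]-1-oxo-3,4-dihydro-1H-isochromene-3-carboxylate
Product: 11 (2E)-3-[(3S,4R)-5,8-dihydroxy-6-methoxy-3-(methoxycarbonyl)-1-oxo-3,4-dihydro-1H-isochromen-4-yl]-4-methoxy-4-oxobut-2-enoic acid
Conditions: NaClO2, NaH2PO4, 2-methyl-2-butene (large excess), tBuOH/H2O, 0 °C; aq. Na2S2O4 wash
Reagents that add atoms: sodium chlorite, [Na+].[O-]Cl=O
Why: Pinnick oxidation should turn the enal into the enoic acid under buffered, non-basic conditions that spare the base-sensitive C4–H/C3–O2 array and both stereocentres, the alkene scavenger removing hypochlorous acid and the dithionite wash returning any quinone to the hydroquinone.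

Step 6
Reactants: 11 (2E)-3-[(3S,4R)-5,8-dihydroxy-6-methoxy-3-(methoxycarbonyl)-1-oxo-3,4-dihydro-1H-isochromen-4-yl]-4-methoxy-4-oxobut-2-enoic acid
Product: 12 (2E)-4-methoxy-4-oxo-3-[(3S,4R)-5,6,8-trihydroxy-3-(methoxycarbonyl)-1-oxo-3,4-dihydro-1H-isochromen-4-yl]but-2-enoic acid
Conditions: BBr3 (6 equiv), CH2Cl2, −78 to −20 °C, under argon; then H2O
Reagents that add atoms: none
Why: Boron tribromide cleavage of the aryl methyl ether, assisted by the aryloxyboron species formed at the neighbouring O5, should proceed at low temperature where the methyl esters, the lactone and the two stereocentres are expected to survive.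

Compound list
1 | 2,4,5-trimethoxybenzoic acid | COc1cc(OC)c(C(=O)O)cc1OC | starting material
2 | 4-methoxy-3,6-dioxocyclohexa-1,4-diene-1-carboxylic acid | COC1=CC(=O)C(C(=O)O)=CC1=O | intermediate
3 | dimethyl (E)-pent-2-enedioate (dimethyl glutaconate) | COC(=O)/C=C/CC(=O)OC | starting material
4 | 2,2-dimethoxyacetaldehyde | COC(OC)C=O | starting material
5 | dimethyl (2E)-4-[(E)-2,2-dimethoxyethylidene]pent-2-enedioate | COC(=O)/C=C/C(=C\C(OC)OC)C(=O)OC | intermediate
6 | dimethyl (2E)-4-[(E)-2-oxoethylidene]pent-2-enedioate | COC(=O)/C=C/C(=C\C=O)C(=O)OC | intermediate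
7 | vinylogous iminium ion from 6 and the (R)-catalyst (cation, catalyst-bound) | COC(=O)/C=C/C(C(=O)OC)=C\C=[N+]1CCC[C@@H]1C(c1ccccc1)(c1ccccc1)O[Si](C)(C)C | intermediate (not isolated)
8 | dienamine formed by 1,6-addition of the carboxylate of 2 to 7 (catalyst-bound, 3S) | COC(=O)[C@@H](OC(=O)C1=CC(=O)C(OC)=CC1=O)/C=C(C(=O)OC)/C=C/N1CCC[C@@H]1C(c1ccccc1)(c1ccccc1)O[Si](C)(C)C | intermediate (not isolated)
9 | methyl (3S,4R)-6-methoxy-4-[(E)-1-methoxy-1,4-dioxobut-2-en-2-yl]-1,5,8-trioxo-3,4,4a,5,8,8a-hexahydro-1H-isochromene-3-carboxylate (ene-dione adduct; C4a and C8a transient, not defined) | COC(=O)/C(=C/C=O)[C@H]1C2C(=O)C(OC)=CC(=O)C2C(=O)O[C@@H]1C(=O)OC | intermediate (not isolated)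
10 | methyl (3S,4R)-5,8-dihydroxy-6-methoxy-4-[(E)-1-methoxy-1,4-dioxobut-2-en-2-yl]-1-oxo-3,4-dihydro-1H-isochromene-3-carboxylate | COC(=O)/C(=C/C=O)[C@H]1c2c(O)c(OC)cc(O)c2C(=O)O[C@@H]1C(=O)OC | intermediate
11 | (2E)-3-[(3S,4R)-5,8-dihydroxy-6-methoxy-3-(methoxycarbonyl)-1-oxo-3,4-dihydro-1H-isochromen-4-yl]-4-methoxy-4-oxobut-2-enoic acid | COC(=O)/C(=C/C(=O)O)[C@H]1c2c(O)c(OC)cc(O)c2C(=O)O[C@@H]1C(=O)OC | intermediate
12 | (2E)-4-methoxy-4-oxo-3-[(3S,4R)-5,6,8-trihydroxy-3-(methoxycarbonyl)-1-oxo-3,4-dihydro-1H-isochromen-4-yl]but-2-enoic acid | COC(=O)/C(=C/C(=O)O)[C@H]1c2c(O)c(O)cc(O)c2C(=O)O[C@@H]1C(=O)OC | target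

Total step count: 6
Longest linear sequence: 5 steps (steps 2, 3, 4, 5 and 6, from 3 and 4 to 12)

Steps most likely to fail

1. Step 4. The carboxylate may add to the β-carbon or not at all, the amine may be consumed by addition to the quinone, the facial selectivity may be poor, or the lactone may reopen by vinylogous retro-oxa-Michael reaction. The fallback uses known chemistry at the isocoumarin oxidation level; it sets out from 1 and comes back to the route at 12. Acylation of dimethylsulfoxonium methylide (Me3S(O)I, KOtBu) with dimethyl oxalate should give methyl 3-[dimethyl(oxo)-λ6-sulfanylidene]-2-oxopropanoate F1. Carboxylate-directed C–H acylmethylation of 1 with F1 ([Cp*RhCl2]2, NaOAc, 1,2-dichloroethane, 80 °C) and cyclodehydration in the same flask should give methyl 5,6,8-trimethoxy-1-oxo-1H-isochromene-3-carboxylate F2. Michael addition of the sodium salt of trimethyl phosphonoacetate to C4 of F2 (NaH, THF) should give the phosphonate adduct F3. Horner–Wadsworth–Emmons olefination of F3 in the same flask with tert-butyl glyoxylate, then equilibration at C3, should give the racemic trans tert-butyl ester F4. Preparative HPLC on a chiral stationary phase should give the (3S,4R)-tert-butyl ester F5. BBr3 (CH2Cl2, −78 to 0 °C) then removes the three aryl methyl groups and the tert-butyl group to give 12.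

2. Step 5. Chlorite or hypochlorous acid may oxidise or chlorinate the electron-rich hydroquinone ring faster than the aldehyde is oxidised. The fallback takes the phenols out of play; it sets out from 10 and comes back at 11. Silylation (TBSOTf, 2,6-lutidine, CH2Cl2) should give the bis(tert-butyldimethylsilyl) ether of the enal F6. Pinnick oxidation as in step 5 should give the bis-silylated acid F7, and HF·pyridine in THF should then return 11.

3. Step 6. The boron Lewis acid may also cleave a methyl ester or open the lactone. The fallback replaces ether cleavage by a redox relay; it sets out from 11 and comes back at 12. Oxidation with PhI(OAc)2 (MeCN/H2O, 0 °C) should give the methoxyquinone acid F8, whose methoxy group is now a vinylogous ester. Dilute aqueous HCl in THF should hydrolyse it to the hydroxyquinone acid F9 far faster than the carboxylic esters, and Na2S2O4 should reduce F9 to 12.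

Further compounds
F1 | step 4 | methyl 3-[dimethyl(oxo)-λ6-sulfanylidene]-2-oxopropanoate | COC(=O)C(=O)C=S(C)(C)=O
F2 | step 4 | methyl 5,6,8-trimethoxy-1-oxo-1H-isochromene-3-carboxylate | COC(=O)C1=Cc2c(OC)c(OC)cc(OC)c2C(=O)O1
F3 | step 4 | methyl 4-[1-(dimethoxyphosphoryl)-2-methoxy-2-oxoethyl]-5,6,8-trimethoxy-1-oxo-3,4-dihydro-1H-isochromene-3-carboxylate (racemic) | COC(=O)C(C1c2c(OC)c(OC)cc(OC)c2C(=O)OC1C(=O)OC)P(=O)(OC)OC
F4 | step 4 | methyl 4-[(E)-4-tert-butoxy-1-methoxy-1,4-dioxobut-2-en-2-yl]-5,6,8-trimethoxy-1-oxo-3,4-dihydro-1H-isochromene-3-carboxylate (racemic trans) | COC(=O)/C(=C/C(=O)OC(C)(C)C)C1c2c(OC)c(OC)cc(OC)c2C(=O)OC1C(=O)OC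
F5 | step 4 | methyl (3S,4R)-4-[(E)-4-tert-butoxy-1-methoxy-1,4-dioxobut-2-en-2-yl]-5,6,8-trimethoxy-1-oxo-3,4-dihydro-1H-isochromene-3-carboxylate | COC(=O)/C(=C/C(=O)OC(C)(C)C)[C@H]1c2c(OC)c(OC)cc(OC)c2C(=O)O[C@@H]1C(=O)OC
F6 | step 5 | methyl (3S,4R)-5,8-bis(tert-butyldimethylsilyloxy)-6-methoxy-4-[(E)-1-methoxy-1,4-dioxobut-2-en-2-yl]-1-oxo-3,4-dihydro-1H-isochromene-3-carboxylate | COC(=O)/C(=C/C=O)[C@H]1c2c(O[Si](C)(C)C(C)(C)C)c(OC)cc(O[Si](C)(C)C(C)(C)C)c2C(=O)O[C@@H]1C(=O)OC
F7 | step 5 | (2E)-3-[(3S,4R)-5,8-bis(tert-butyldimethylsilyloxy)-6-methoxy-3-(methoxycarbonyl)-1-oxo-3,4-dihydro-1H-isochromen-4-yl]-4-methoxy-4-oxobut-2-enoic acid | COC(=O)/C(=C/C(=O)O)[C@H]1c2c(O[Si](C)(C)C(C)(C)C)c(OC)cc(O[Si](C)(C)C(C)(C)C)c2C(=O)O[C@@H]1C(=O)OC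
F8 | step 6 | (2E)-4-methoxy-3-[(3S,4R)-6-methoxy-3-(methoxycarbonyl)-1,5,8-trioxo-3,4,5,8-tetrahydro-1H-isochromen-4-yl]-4-oxobut-2-enoic acid | COC(=O)/C(=C/C(=O)O)[C@H]1C2=C(C(=O)C=C(OC)C2=O)C(=O)O[C@@H]1C(=O)OC
F9 | step 6 | (2E)-3-[(3S,4R)-6-hydroxy-3-(methoxycarbonyl)-1,5,8-trioxo-3,4,5,8-tetrahydro-1H-isochromen-4-yl]-4-methoxy-4-oxobut-2-enoic acid | COC(=O)/C(=C/C(=O)O)[C@H]1C2=C(C(=O)C=C(O)C2=O)C(=O)O[C@@H]1C(=O)OC
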